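**Retrosynthetic overview** (locants are those of the benzofuran-6-one: O1, C2 aryl, C3 methyl, C3a allyl-bearing quaternary carbon, C4=C5(OMe), C6=O, C7, C7a; precursors keep them)
- C4=C5 is opened by an intramolecular aldol condensation, giving oxolane 19 with a formyl group (C4) on C3a and a 3-methoxy-2-oxopropyl chain (C7–C6–C5) on C7a.
- Enabling feature: in the oxolane ring the O-bearing methine C7a is bonded to the quaternary carbon C3a, and C3a carries C4 of the cyclohexenone ring at a position that can be a formyl carbon. This is the 3-formyloxolane retron of a Prins–pinacol reaction, which unites 3,4-dimethoxybenzaldehyde with an anti allylic 1,2-diol (carbinol carbons C7a and C4), forms C2–C3 and then C3a–C7a, and sets C2, C3 and C3a from C7a.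
- The diol comes from Felkin addition of (E)-hexa-2,5-dien-3-yllithium to an α-silyloxy aldehyde; (R)-glycidol supplies C4, C7a and C7, and 2-(methoxymethyl)-1,3-dithiane supplies C6 (masked ketone) and C5–OMe.
- Ring order: oxolane ring first (step 9), cyclohexenone ring second (step 11).

Key step: step 9

Step 1
Reactants: 1 1,1,2-trimethoxyethane
Product: 2 2-(methoxymethyl)-1,3-dithiane
Conditions: propane-1,3-dithiol, BF3·OEt2, CH2Cl2, 0 °C → rt
Reagents that add atoms: propane-1,3-dithiol, SCCCS
Why: BF3-promoted exchange of a dimethyl acetal for the cyclic dithioacetal (thioacetalisation) should be clean, and no stereocentre is formed.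

Step 2
Reactants: 2 2-(methoxymethyl)-1,3-dithiane; 3 (R)-glycidol
Product: 6 (2S)-3-[2-(methoxymethyl)-1,3-dithian-2-yl]propane-1,2-diol, via lithiated dithiane 4 (not isolated), via lithium glycidoxide 5 (not isolated)
Conditions: 2 (2.2 equiv), n-BuLi (2.2 equiv), THF, −30 °C; then 3 (1 equiv), −30 → 0 °C; aq. NH4Cl
Reagents that add atoms: none
Why: Corey–Seebach dithiane alkylation in which one equivalent of 4 deprotonates 3 to 5 (returning 2) and the second opens the epoxide at its CH2 terminus (SN2), so the glycidol stereocentre is untouched and becomes the (S)-carbinol that ends as C7a; Payne rearrangement of 5 is degenerate, and keeping 4 at or below −30 °C should suppress β-loss of LiOMe.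

Step 3
Reactants: 6 (2S)-3-[2-(methoxymethyl)-1,3-dithian-2-yl]propane-1,2-diol
Product: 7 (2S)-3-[2-(methoxymethyl)-1,3-dithian-2-yl]-1,2-bis(triethylsilyloxy)propane
Conditions: TESCl, imidazole, DMF, 0 °C → rt
Reagents that add atoms: chlorotriethylsilane, CC[Si](Cl)(CC)CC
Why: Routine imidazole-mediated silylation of both hydroxyls sets up selective unmasking of the primary position.

Step 4
Reactants: 7 (2S)-3-[2-(methoxymethyl)-1,3-dithian-2-yl]-1,2-bis(triethylsilyloxy)propane
Product: 8 (2S)-3-[2-(methoxymethyl)-1,3-dithian-2-yl]-2-(triethylsilyloxy)propanal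
Conditions: (COCl)2, DMSO, CH2Cl2, −78 → −30 °C; then Et3N, −78 → 0 °C
Reagents that add atoms: none
Why: Under Swern conditions a primary triethylsilyl ether is cleaved and oxidised in the flask while the secondary one survives (direct Swern oxidation of primary TES ethers), so the α-silyloxy aldehyde should form without touching the dithiane or the stereocentre.

Step 5
Reactants: 9 acetaldehyde
Product: 10 1,1-dibromoprop-1-ene
Conditions: CBr4, PPh3, Zn dust, CH2Cl2, 0 °C → rt
Reagents that add atoms: tetrabromomethane, BrC(Br)(Br)Br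
Why: Ramirez dibromo-olefination (first stage of the Corey–Fuchs sequence) of an aldehyde with the ylide made from CBr4, PPh3 and Zn.

Step 6
Reactants: 10 1,1-dibromoprop-1-ene; 11 allyltributylstannane
Product: 12 (2Z)-3-bromohexa-2,5-diene
Conditions: Pd2(dba)3 (cat.), tri(2-furyl)phosphine, toluene, 90 °C
Reagents that add atoms: none
Why: trans-Selective Stille monocoupling of a 1,1-dibromoalkene, in which zerovalent palladium inserts into the less hindered C–Br bond trans to methyl, so the remaining bromine is cis to methyl (the Z isomer).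

Step 7
Reactants: 12 (2Z)-3-bromohexa-2,5-diene; 8 (2S)-3-[2-(methoxymethyl)-1,3-dithian-2-yl]-2-(triethylsilyloxy)propanal
Product: 14 (2Z,4R,5S)-6-[2-(methoxymethyl)-1,3-dithian-2-yl]-3-(prop-2-en-1-yl)-5-(triethylsilyloxy)hex-2-en-4-ol, via vinyllithium 13 (not isolated)
Conditions: 12, t-BuLi (2 equiv), Et2O, −78 °C; then 8, −78 °C; aq. NH4Cl
Reagents that add atoms: none
Why: Bromine–lithium exchange proceeds with retention of alkene geometry (kept at −78 °C to avoid proton transfer from the skipped-diene methylene), and the vinyllithium should add to the α-silyloxy aldehyde under Felkin–Anh (non-chelation) control, setting the new carbinol centre (4R) anti to the silyloxy group.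

Step 8
Reactants: 14 (2Z,4R,5S)-6-[2-(methoxymethyl)-1,3-dithian-2-yl]-3-(prop-2-en-1-yl)-5-(triethylsilyloxy)hex-2-en-4-ol
Product: 15 (2Z,4R,5S)-6-[2-(methoxymethyl)-1,3-dithian-2-yl]-3-(prop-2-en-1-yl)hex-2-ene-4,5-diol
Conditions: TBAF, AcOH, THF, 0 °C
Reagents that add atoms: none
Why: Buffered fluoride cleavage of the secondary triethylsilyl ether should free the anti 1,2-diol without affecting the dithiane or the allylic alcohol.

Step 9
Reactants: 15 (2Z,4R,5S)-6-[2-(methoxymethyl)-1,3-dithian-2-yl]-3-(prop-2-en-1-yl)hex-2-ene-4,5-diol; 16 3,4-dimethoxybenzaldehyde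
Product: 18 (2S,3S,4R,5S)-5-(3,4-dimethoxyphenyl)-2-{[2-(methoxymethyl)-1,3-dithian-2-yl]methyl}-4-methyl-3-(prop-2-en-1-yl)oxolane-3-carbaldehyde, via dioxolane acetal 17 (not isolated)
Conditions: BF3·OEt2 (3 equiv), MgSO4, CH2Cl2, −55 → −20 °C; cold aq. NaHCO3
Reagents that add atoms: none
Why: BF3·OEt2 condenses 15 with 16 to the dioxolane 17 and reopens it to the (E)-oxocarbenium ion on the C7a oxygen; the (Z)-alkene attacks it through C3 in a chair (6-endo Prins cyclisation, C2–C3 bond) to give an oxan-4-yl cation centred on C3a, and the C4–C7a ring bond then migrates from C4 to C3a with retention at C7a while the C4 hydroxyl collapses to the formyl group (pinacol shift). The closest known reaction type is the Prins–pinacol synthesis of 3-acyl and 3-formyl tetrahydrofurans from allylic 1,2-diols and aldehydes. The oxolane ring is the only ring closed, and it is closed by the C3a–C7a bond in a suprafacial ring-contracting 1,2-shift of the six-membered oxane (if the 2-oxonia-Cope/aldol alternative operates, by a 5-endo aldol closure to the same constitution). C2 is controlled by the equatorial aryl group of the (E)-oxocarbenium ion opposite the equatorial C7a side chain (aryl and C7 cis across O1), C3 by the (Z)-alkene, whose methyl group is axial and therefore cis to the aryl group, and C3a by the syn addition of C2 and C7a across the alkene, which keeps the formyl group cis to methyl and puts allyl on the other face, while C7a, carried over from (R)-glycidol, fixes the absolute sense. The step needs the ring bond to migrate faster than the axial C4 hydrogen shifts or the cation loses a proton, and it needs ionisation at the acetal carbon and not at the allylic C4–O bond; the lone-pair push of the C4 oxygen, the chair of the anti diol with all large groups equatorial and the low temperature are relied on, and the easily ionised electron-rich aryl acetal helps the second point.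

Step 10
Reactants: 18 (2S,3S,4R,5S)-5-(3,4-dimethoxyphenyl)-2-{[2-(methoxymethyl)-1,3-dithian-2-yl]methyl}-4-methyl-3-(prop-2-en-1-yl)oxolane-3-carbaldehyde
Product: 19 (2S,3S,4R,5S)-5-(3,4-dimethoxyphenyl)-2-(3-methoxy-2-oxopropyl)-4-methyl-3-(prop-2-en-1-yl)oxolane-3-carbaldehyde
Conditions: MeI, CaCO3, MeCN/H2O (9:1), 45 °C
Reagents that add atoms: water, O
Why: S-Methylation of the dithiane and hydrolysis of the sulfonium salt (MeI/CaCO3 dethioacetalisation) should unmask the methoxymethyl ketone under near-neutral conditions that leave the non-enolisable aldehyde, the alkene and the benzylic ether intact.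

Step 11
Reactants: 19 (2S,3S,4R,5S)-5-(3,4-dimethoxyphenyl)-2-(3-methoxy-2-oxopropyl)-4-methyl-3-(prop-2-en-1-yl)oxolane-3-carbaldehyde
Product: 21 (2S,3R,3aR,7aS)-2-(3,4-dimethoxyphenyl)-5-methoxy-3-methyl-3a-(prop-2-en-1-yl)-3,3a,7,7a-tetrahydro-1-benzofuran-6(2H)-one (target), via aldol adduct 20 (not isolated)
Conditions: dibenzylammonium trifluoroacetate (cat.), benzene, 50 °C
Reagents that add atoms: none
Why: Amine-salt-catalysed intramolecular aldol condensation in which only enolisation towards the methoxy-bearing C5 can close a six-membered ring onto the non-enolisable C4 aldehyde (the C7 side would give a four-membered ring), and E1cB loss of water gives the 5-methoxy enone; no stereocentre is created and the near-neutral medium should spare the β-alkoxy ketone.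

**Compound list**
1 | 1,1,2-trimethoxyethane | COCC(OC)OC | starting material
2 | 2-(methoxymethyl)-1,3-dithiane | COCC1SCCCS1 | intermediate
3 | (R)-glycidol, (2R)-oxiran-2-ylmethanol | OC[C@@H]1CO1 | starting material
4 | 2-lithio-2-(methoxymethyl)-1,3-dithiane | [Li]C1(COC)SCCCS1 | intermediate (not isolated)
5 | lithium (R)-glycidoxide | [Li+].[O-]C[C@@H]1CO1 | intermediate (not isolated)
6 | (2S)-3-[2-(methoxymethyl)-1,3-dithian-2-yl]propane-1,2-diol | OC[C@@H](O)CC1(COC)SCCCS1 | intermediate
7 | (2S)-3-[2-(methoxymethyl)-1,3-dithian-2-yl]-1,2-bis(triethylsilyloxy)propane | CC[Si](CC)(CC)OC[C@@H](O[Si](CC)(CC)CC)CC1(COC)SCCCS1 | intermediate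
8 | (2S)-3-[2-(methoxymethyl)-1,3-dithian-2-yl]-2-(triethylsilyloxy)propanal | O=C[C@@H](O[Si](CC)(CC)CC)CC1(COC)SCCCS1 | intermediate
9 | acetaldehyde | CC=O | starting material
10 | 1,1-dibromoprop-1-ene | CC=C(Br)Br | intermediate
11 | allyltributylstannane | C=CC[Sn](CCCC)(CCCC)CCCC | starting material
12 | (2Z)-3-bromohexa-2,5-diene | C/C=C(\Br)CC=C | intermediate
13 | (2E)-hexa-2,5-dien-3-yllithium | C/C=C(\[Li])CC=C | intermediate (not isolated)
14 | (2Z,4R,5S)-6-[2-(methoxymethyl)-1,3-dithian-2-yl]-3-(prop-2-en-1-yl)-5-(triethylsilyloxy)hex-2-en-4-ol | C/C=C(CC=C)\[C@@H](O)[C@@H](O[Si](CC)(CC)CC)CC1(COC)SCCCS1 | intermediate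
15 | (2Z,4R,5S)-6-[2-(methoxymethyl)-1,3-dithian-2-yl]-3-(prop-2-en-1-yl)hex-2-ene-4,5-diol (anti diol) | C/C=C(CC=C)\[C@@H](O)[C@@H](O)CC1(COC)SCCCS1 | intermediate
16 | 3,4-dimethoxybenzaldehyde | COc1ccc(C=O)cc1OC | starting material
17 | (4R,5S)-2-(3,4-dimethoxyphenyl)-4-[(2Z)-hexa-2,5-dien-3-yl]-5-{[2-(methoxymethyl)-1,3-dithian-2-yl]methyl}-1,3-dioxolane (both epimers at the acetal carbon) | C/C=C(CC=C)\[C@H]1OC(c2ccc(OC)c(OC)c2)O[C@H]1CC3(COC)SCCCS3 | intermediate (not isolated)
18 | (2S,3S,4R,5S)-5-(3,4-dimethoxyphenyl)-2-{[2-(methoxymethyl)-1,3-dithian-2-yl]methyl}-4-methyl-3-(prop-2-en-1-yl)oxolane-3-carbaldehyde | C=CC[C@@]1(C=O)[C@H](CC2(COC)SCCCS2)O[C@H](c2ccc(OC)c(OC)c2)[C@@H]1C | intermediate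
19 | (2S,3S,4R,5S)-5-(3,4-dimethoxyphenyl)-2-(3-methoxy-2-oxopropyl)-4-methyl-3-(prop-2-en-1-yl)oxolane-3-carbaldehyde | C=CC[C@@]1(C=O)[C@H](CC(=O)COC)O[C@H](c2ccc(OC)c(OC)c2)[C@@H]1C | intermediate
20 | 4-hydroxy-4,5-dihydro derivative of the target (aldol adduct, C4/C5 epimers, other centres as in 21) | C=CC[C@@]12C(O)C(OC)C(=O)C[C@@H]1O[C@H](c1ccc(OC)c(OC)c1)[C@@H]2C | intermediate (not isolated)
21 | (2S,3R,3aR,7aS)-2-(3,4-dimethoxyphenyl)-5-methoxy-3-methyl-3a-(prop-2-en-1-yl)-3,3a,7,7a-tetrahydro-1-benzofuran-6(2H)-one | C=CC[C@@]12C=C(OC)C(=O)C[C@@H]1O[C@H](c1ccc(OC)c(OC)c1)[C@@H]2C | target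

**Step count and risks**
Total step count: 11. Longest linear sequence: 9 steps (1, 2, 3, 4, 7, 8, 9, 10, 11 from compound 1); the bromodiene branch (steps 5 and 6) joins at step 7.

Steps most likely to fail:

1. Step 9. In the favoured chair the C4–H bond is axial and aligned with the empty orbital at C3a, so a 1,2-hydride shift (leading to an oxan-3-one) or proton loss from the allyl methylene may outrun migration of the C4–C7a ring bond. Reversible ionisation of the benzylic C2–O1 bond by BF3 could also erode C2. The fallback sets out from 14 and comes back at 18. Mitsunobu inversion of the C4 carbinol of 14 with 4-nitrobenzoic acid (PPh3, DIAD, THF) should give the (4S) 4-nitrobenzoate F1. Methanolysis (K2CO3, MeOH) gives the syn alcohol F2, and desilylation (TBAF, AcOH) the syn diol F3, which is condensed with 16 under the conditions of step 9. In the chair of the syn series that keeps the C7a side chain equatorial, the C4 oxygen is axial and C4–H lies in the nodal plane of the cation. This is the geometry of the known ring-enlarging furan annulations of cis-1-alkenylcycloalkane-1,2-diols, so only the ring bond is aligned for migration; the price is a 1,3-diaxial methyl/hydroxyl contact.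

2. Step 6. Oxidative addition may lose its preference for the C–Br bond trans to methyl, a second coupling may follow, or a palladium hydride may move the skipped diene into conjugation; 10 and 12 are also volatile. The fallback sets out from 8 and comes back at 14, so steps 5 to 7 are then not needed. Felkin addition of 1-propynylmagnesium bromide to 8 (THF, −78 °C) should give the propargylic alcohol F4. Palladium-catalysed syn-hydrostannation (Bu3SnH, PdCl2(PPh3)2, THF) places tin on the alkyne carbon next to the carbinol and hydrogen cis to it, giving the (E)-vinylstannane F5. Stille coupling of F5 with allyl bromide (Pd2(dba)3, AsPh3, THF, 50 °C) replaces tin by allyl with retention and gives 14.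

3. Step 11. Enolisation or enamine formation towards C7 can expel the ring oxygen from C7a (retro-oxa-Michael), and re-addition would scramble C7a; attack on the neopentyl aldehyde may also be slow. The fallback sets out from 19 and comes back at 21 by a regiodefined Mukaiyama route. Compound 19 is converted (TMSOTf, Et3N, CH2Cl2, −78 °C) into the silyl enol ether F6 on the methoxy-bearing side. BF3·OEt2 at −78 °C then closes the ring to the aldol 20, which is isolated in this variant. Dehydration of 20 through the mesylate F7 (MsCl, Et3N, CH2Cl2, 0 °C → rt, E1cB) gives 21.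

Further compounds
F1 | step 9 | (2Z,4S,5S)-6-[2-(methoxymethyl)-1,3-dithian-2-yl]-3-(prop-2-en-1-yl)-5-(triethylsilyloxy)hex-2-en-4-yl 4-nitrobenzoate | C/C=C(CC=C)\[C@H](OC(=O)c1ccc(cc1)[N+](=O)[O-])[C@@H](O[Si](CC)(CC)CC)CC1(COC)SCCCS1
F2 | step 9 | (2Z,4S,5S)-6-[2-(methoxymethyl)-1,3-dithian-2-yl]-3-(prop-2-en-1-yl)-5-(triethylsilyloxy)hex-2-en-4-ol | C/C=C(CC=C)\[C@H](O)[C@@H](O[Si](CC)(CC)CC)CC1(COC)SCCCS1
F3 | step 9 | (2Z,4S,5S)-6-[2-(methoxymethyl)-1,3-dithian-2-yl]-3-(prop-2-en-1-yl)hex-2-ene-4,5-diol (syn diol) | C/C=C(CC=C)\[C@H](O)[C@@H](O)CC1(COC)SCCCS1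
F4 | step 6 | (2S,3R)-1-[2-(methoxymethyl)-1,3-dithian-2-yl]-2-(triethylsilyloxy)hex-4-yn-3-ol | CC#C[C@@H](O)[C@@H](O[Si](CC)(CC)CC)CC1(COC)SCCCS1
F5 | step 6 | (2E,4S,5S)-6-[2-(methoxymethyl)-1,3-dithian-2-yl]-3-(tributylstannyl)-5-(triethylsilyloxy)hex-2-en-4-ol | C/C=C(/[Sn](CCCC)(CCCC)CCCC)[C@@H](O)[C@@H](O[Si](CC)(CC)CC)CC1(COC)SCCCS1
F6 | step 11 | (2S,3S,4R,5S)-5-(3,4-dimethoxyphenyl)-2-[(2Z)-3-methoxy-2-(trimethylsilyloxy)prop-2-en-1-yl]-4-methyl-3-(prop-2-en-1-yl)oxolane-3-carbaldehyde | C=CC[C@@]1(C=O)[C@H](C/C(O[Si](C)(C)C)=C/OC)O[C@H](c2ccc(OC)c(OC)c2)[C@@H]1C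
F7 | step 11 | 4-methanesulfonate of aldol adduct 20 | C=CC[C@@]12C(OS(C)(=O)=O)C(OC)C(=O)C[C@@H]1O[C@H](c1ccc(OC)c(OC)c1)[C@@H]2C
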